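Everything rests on unfolding the tetrahydrofuran (O1, C2 carrying the free-phenol ring A, C3, C4, C5 carrying the methoxy ring B) to a γ-lactone. O1–C2 becomes the acyl–oxygen bond, and the sterically disfavoured cis pair, C4 methyl and ring B on C5, is already in place. A chiral triazolylidene converts crotonaldehyde into a homoenolate that adds to vanillin tosylate, forming C4–C5 and O1–C2, the lactone ring and both stereocentres in a single operation. The precursors are only (E)-crotonaldehyde and the electron-poor sulfonate-protected vanillin. C3 methylation, sulfone-mediated arylation at C2 with ring A, and two lactate-derived arms complete manassantin B1.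

Key step: step 2

Remark: the triazolium antipode that delivers (4R,5S) is taken to be the (5aS,10bR) salt and is to be confirmed in a test run (the mirror-image salt is equally available); 3,4-dimethoxyphenylmagnesium bromide is bought as a THF solution.

Step 1
Reactants: 1 vanillin
Product: 2 vanillin tosylate (4-formyl-2-methoxyphenyl 4-methylbenzenesulfonate)
Conditions: TsCl, Et3N, CH2Cl2, 0 °C → rt
Reagents that add atoms: p-toluenesulfonyl chloride (TsCl), Cc1ccc(cc1)S(=O)(=O)Cl
Why: Sulfonylation of the phenol with TsCl and an amine base (sulfonate ester formation) is routine and leaves the aldehyde untouched, and the resulting sulfonate makes the formyl group more electrophilic.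

Step 2
Reactants: 2 vanillin tosylate (1.5 equiv), 3 (E)-crotonaldehyde
Product: 4 (4R,5S)-5-[3-methoxy-4-(tosyloxy)phenyl]-4-methyloxolan-2-one (methyl and aryl cis)
Conditions: (5aS,10bR)-2-mesityl-5a,10b-dihydro-4H,6H-indeno[2,1-b][1,2,4]triazolo[4,3-d][1,4]oxazin-2-ium chloride (10 mol %), 1,8-diazabicyclo[5.4.0]undec-7-ene (DBU, 10 mol %), THF, rt, slow addition of 3
Reagents that add atoms: none
Why: The free carbene adds to the formyl carbon of 3 and proton transfer gives the conjugated enaminol (homoenolate equivalent), whose β-carbon attacks the aldehyde carbon of 2 to form C4–C5; tautomerisation to the acyl azolium is followed by attack of the new alkoxide on the acyl carbon, which forms O1–C2 and releases the carbene. The closest known reaction type is the N-heterocyclic-carbene-catalysed homoenolate [3+2] annulation of enals with aryl aldehydes, which gives cis-4,5-disubstituted γ-butyrolactones. The one ring is closed by a 5-exo-trig acyl substitution (lactonisation) on the acyl azolium. C4 and C5 arise together in the C–C bond-forming event: their cis relation comes from the compact arrangement of enaminol and aldehyde that is inherent to this annulation, and their absolute sense (4R,5S) from the aminoindane wall of the triazolylidene, which leaves one face of the homoenolate open. The step needs cross- over self-annulation, which the electron-poor sulfonate-bearing aldehyde (in excess, with slow addition of 3) should secure, and cis over trans plus one enantiomer, where the level of induction with a β-methyl enal is the open question; the tosylate is expected to give a crystalline lactone that can be enriched by recrystallisation.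

Step 3
Reactants: 4 cis-lactone
Product: 5 (3R,4R,5S)-5-[3-methoxy-4-(tosyloxy)phenyl]-3,4-dimethyloxolan-2-one (3,4-trans, 4,5-cis)
Conditions: LiN(SiMe3)2, THF, −78 °C; MeI, −78 → −40 °C
Reagents that add atoms: iodomethane (MeI), CI
Why: Alkylation of the lithium lactone enolate with MeI occurs on the face opposite the cis-disposed C4 methyl and C5 aryl groups, so the new C3 methyl (3R) is trans to the C4 methyl; the aryl sulfonate is inert to the hindered amide base at −78 °C.

Step 4
Reactants: 5 dimethyl lactone
Product: 6 (3R,4R,5S)-5-[3-methoxy-4-(tosyloxy)phenyl]-3,4-dimethyloxolan-2-ol (lactol, both C2 epimers)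
Conditions: i-Bu2AlH, CH2Cl2, −78 °C; aq. potassium sodium tartrate
Reagents that add atoms: none
Why: Partial reduction of a lactone by i-Bu2AlH at −78 °C stops at the aluminium hemiacetal, which gives the lactol on work-up (lactone-to-lactol reduction) without touching the aryl sulfonate or the three ring stereocentres.

Step 5
Reactants: 6 lactol
Product: 7 (3R,4R,5S)-5-[3-methoxy-4-(tosyloxy)phenyl]-3,4-dimethyl-2-(phenylsulfonyl)oxolane (both C2 epimers)
Conditions: PhSO2H, CaCl2, CH2Cl2, rt
Reagents that add atoms: benzenesulfinic acid, O=S(O)c1ccccc1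
Why: Acid-assisted ionisation of the lactol to the C2 oxocarbenium ion and capture by sulfinate at sulfur gives the anomeric sulfone (2-sulfonyl cyclic ether formation), CaCl2 taking up the water; the C2 configuration is of no consequence.

Step 6
Reactants: 8 2-(benzyloxy)phenol
Product: 9 2-(benzyloxy)-4-bromophenol
Conditions: NBS, MeCN, 0 °C
Reagents that add atoms: N-bromosuccinimide (NBS), O=C1CCC(=O)N1Br
Why: Electrophilic aromatic bromination with NBS goes para to the free hydroxyl, the strongest donor on the ring, as is usual for 2-alkoxyphenols.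

Step 7
Reactants: 9 2-(benzyloxy)-4-bromophenol
Product: 10 [2-(benzyloxy)-4-bromophenoxy](tert-butyl)dimethylsilane
Conditions: TBSCl, imidazole, DMF, rt
Reagents that add atoms: tert-butyldimethylsilyl chloride (TBSCl), CC(C)(C)[Si](C)(C)Cl
Why: Imidazole-promoted silylation of the phenol is standard, and the silyl ether survives organomagnesium formation yet falls to hydroxide later.

Step 8
Reactants: 7 anomeric sulfone, 10 silyl-protected aryl bromide
Product: 13 (2S,3R,4R,5S)-2-[3-(benzyloxy)-4-(tert-butyldimethylsilyloxy)phenyl]-5-[3-methoxy-4-(tosyloxy)phenyl]-3,4-dimethyloxolane, via arylmagnesium bromide 11 (not isolated), via arylzinc bromide 12 (not isolated)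
Conditions: 10, Mg, THF, 50 °C; ZnBr2, THF, rt; then 7, THF, rt
Reagents that add atoms: none
Why: Magnesium and zinc halide assist departure of benzenesulfinate to give the C2 oxocarbenium ion, and the arylzinc adds to the face away from the C5 aryl group by inside attack on the envelope that keeps the C3 methyl pseudo-equatorial, so ring A ends cis to the C3 methyl and trans to ring B (2S); this substitution of 2-sulfonyl cyclic ethers by organozinc reagents is documented for 2,3-cis-3,4-trans-4,5-cis diaryl dimethyl tetrahydrofurans.

Step 9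
Reactants: 13 protected tetrahydrofuran
Product: 14 2-(benzyloxy)-4-[(2S,3R,4R,5S)-5-(4-hydroxy-3-methoxyphenyl)-3,4-dimethyloxolan-2-yl]phenol
Conditions: KOH, MeOH/THF/H2O, 60 °C; then dilute HCl to pH 6
Reagents that add atoms: none
Why: Hydroxide attacks sulfur of the aryl sulfonate and silicon of the aryl silyl ether (sulfonate ester hydrolysis and desilylation), releasing both para-phenols at once, while the benzyl ether and the four ring stereocentres, none of which bears an acidic hydrogen, are unaffected.

Step 10
Reactants: 15 ethyl (S)-lactate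
Product: 16 (S)-2-hydroxy-N-methoxy-N-methylpropanamide
Conditions: MeNHOMe·HCl, i-PrMgCl, THF, −20 → 0 °C
Reagents that add atoms: N,O-dimethylhydroxylamine hydrochloride, CNOC.Cl
Why: Aminolysis of the ester by the chloromagnesium amide of N,O-dimethylhydroxylamine (Weinreb amide formation) proceeds on the unprotected hydroxy ester with the stereocentre untouched.

Step 11
Reactants: 16 hydroxy Weinreb amide, 17 3,4-dimethoxyphenylmagnesium bromide
Product: 18 (S)-1-(3,4-dimethoxyphenyl)-2-hydroxypropan-1-one
Conditions: i-PrMgCl (1 equiv), THF, −20 °C; then 17, 0 °C → rt; aq. NH4Cl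
Reagents that add atoms: none
Why: Weinreb ketone synthesis: after deprotonation of the hydroxyl, the aryl Grignard reagent adds once and the chelated tetrahedral intermediate collapses to the ketone only on quench, so neither over-addition nor loss of the (S) centre is expected.

Step 12
Reactants: 18 hydroxy ketone
Product: 19 (S)-1-(3,4-dimethoxyphenyl)-1-oxopropan-2-yl 4-methylbenzenesulfonate
Conditions: TsCl, pyridine, CH2Cl2, 0 °C
Reagents that add atoms: p-toluenesulfonyl chloride (TsCl), Cc1ccc(cc1)S(=O)(=O)Cl
Why: Sulfonylation of the secondary alcohol (sulfonate ester formation) does not break the C–O bond, so the (S) configuration is retained and a carbonyl-activated leaving group results.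

Step 13
Reactants: 14 bisphenol, 19 keto tosylate (2.4 equiv)
Product: 20 bis-ketone, compound 14 in which each of the two phenolic oxygens carries an (R)-1-(3,4-dimethoxyphenyl)-1-oxopropan-2-yl group
Conditions: Cs2CO3, DMF, 0 °C → rt
Reagents that add atoms: none
Why: Each caesium phenoxide displaces the carbonyl-activated secondary tosylate in an SN2 reaction (Williamson ether synthesis) with inversion, so both new aryloxy carbons are (R); the two phenols need no differentiation because both take the same arm.

Step 14
Reactants: 20 bis-ketone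
Product: 21 manassantin B1 benzyl ether (benzyl on the ring A meta oxygen; both arms (1R,2R)-1-(3,4-dimethoxyphenyl)-1-hydroxypropan-2-yl)
Conditions: borohydride exchange resin (polystyrene-bound R–NMe3+ BH4−), MeOH, 0 °C → rt
Reagents that add atoms: none
Why: Hydride from a non-chelating ammonium borohydride attacks each ketone anti to the aryloxy group in the polar Felkin–Anh sense (substrate-controlled ketone reduction), which gives the threo (1R,2R) alcohol in both arms.

Step 15
Reactants: 21 manassantin B1 benzyl ether
Product: 22 manassantin B1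
Conditions: H2 (1 atm), 10% Pd/C, EtOAc, rt
Reagents that add atoms: none
Why: Catalytic hydrogenolysis of the aryl benzyl ether under neutral conditions is much faster than cleavage of the benzylic alcohols or the tetrahydrofuran C–O bonds, so the ring A phenol is freed without touching a stereocentre.

Compound list
1 | vanillin | COc1cc(C=O)ccc1O | starting material
2 | vanillin tosylate (4-formyl-2-methoxyphenyl 4-methylbenzenesulfonate) | COc1cc(C=O)ccc1OS(=O)(=O)c1ccc(C)cc1 | intermediate
3 | (E)-crotonaldehyde | C/C=C/C=O | starting material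
4 | (4R,5S)-5-[3-methoxy-4-(tosyloxy)phenyl]-4-methyloxolan-2-one | O=C1O[C@H](c2ccc(OS(=O)(=O)c3ccc(C)cc3)c(OC)c2)[C@H](C)C1 | intermediate
5 | (3R,4R,5S)-5-[3-methoxy-4-(tosyloxy)phenyl]-3,4-dimethyloxolan-2-one | O=C1O[C@H](c2ccc(OS(=O)(=O)c3ccc(C)cc3)c(OC)c2)[C@H](C)[C@H]1C | intermediate
6 | (3R,4R,5S)-5-[3-methoxy-4-(tosyloxy)phenyl]-3,4-dimethyloxolan-2-ol (C2 epimers) | OC1O[C@H](c2ccc(OS(=O)(=O)c3ccc(C)cc3)c(OC)c2)[C@H](C)[C@H]1C | intermediate
7 | (3R,4R,5S)-5-[3-methoxy-4-(tosyloxy)phenyl]-3,4-dimethyl-2-(phenylsulfonyl)oxolane (C2 epimers) | O=S(=O)(c1ccccc1)C1O[C@H](c2ccc(OS(=O)(=O)c3ccc(C)cc3)c(OC)c2)[C@H](C)[C@H]1C | intermediate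
8 | 2-(benzyloxy)phenol | Oc1ccccc1OCc1ccccc1 | starting material
9 | 2-(benzyloxy)-4-bromophenol | Oc1ccc(Br)cc1OCc1ccccc1 | intermediate
10 | [2-(benzyloxy)-4-bromophenoxy](tert-butyl)dimethylsilane | CC(C)(C)[Si](C)(C)Oc1ccc(Br)cc1OCc1ccccc1 | intermediate
11 | [3-(benzyloxy)-4-(tert-butyldimethylsilyloxy)phenyl]magnesium bromide (formed in the flask) | CC(C)(C)[Si](C)(C)Oc1ccc([Mg]Br)cc1OCc1ccccc1 | intermediate
12 | [3-(benzyloxy)-4-(tert-butyldimethylsilyloxy)phenyl]zinc bromide (formed in the flask) | CC(C)(C)[Si](C)(C)Oc1ccc([Zn]Br)cc1OCc1ccccc1 | intermediate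
13 | (2S,3R,4R,5S)-2-[3-(benzyloxy)-4-(tert-butyldimethylsilyloxy)phenyl]-5-[3-methoxy-4-(tosyloxy)phenyl]-3,4-dimethyloxolane | CC(C)(C)[Si](C)(C)Oc1ccc(cc1OCc1ccccc1)[C@H]1O[C@H](c2ccc(OS(=O)(=O)c3ccc(C)cc3)c(OC)c2)[C@H](C)[C@H]1C | intermediate
14 | 2-(benzyloxy)-4-[(2S,3R,4R,5S)-5-(4-hydroxy-3-methoxyphenyl)-3,4-dimethyloxolan-2-yl]phenol | Oc1ccc(cc1OCc1ccccc1)[C@H]1O[C@H](c2ccc(O)c(OC)c2)[C@H](C)[C@H]1C | intermediate
15 | ethyl (S)-lactate | C[C@H](O)C(=O)OCC | starting material
16 | (S)-2-hydroxy-N-methoxy-N-methylpropanamide | C[C@H](O)C(=O)N(C)OC | intermediate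
17 | 3,4-dimethoxyphenylmagnesium bromide | COc1ccc([Mg]Br)cc1OC | starting material
18 | (S)-1-(3,4-dimethoxyphenyl)-2-hydroxypropan-1-one | C[C@H](O)C(=O)c1ccc(OC)c(OC)c1 | intermediate
19 | (S)-1-(3,4-dimethoxyphenyl)-1-oxopropan-2-yl 4-methylbenzenesulfonate | C[C@H](OS(=O)(=O)c1ccc(C)cc1)C(=O)c1ccc(OC)c(OC)c1 | intermediate
20 | bis-ketone: 14 with an (R)-1-(3,4-dimethoxyphenyl)-1-oxopropan-2-yl group on each phenolic oxygen | COc1ccc(C(=O)[C@@H](C)Oc2ccc([C@H]3O[C@H](c4ccc(O[C@H](C)C(=O)c5ccc(OC)c(OC)c5)c(OC)c4)[C@H](C)[C@H]3C)cc2OCc6ccccc6)cc1OC | intermediate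
21 | manassantin B1 benzyl ether (ring A meta oxygen benzylated, arms (1R,2R)) | COc1ccc([C@@H](O)[C@@H](C)Oc2ccc([C@H]3O[C@H](c4ccc(O[C@H](C)[C@H](O)c5ccc(OC)c(OC)c5)c(OC)c4)[C@H](C)[C@H]3C)cc2OCc6ccccc6)cc1OC | intermediate
22 | manassantin B1 | COc1ccc([C@@H](O)[C@@H](C)Oc2ccc([C@H]3O[C@H](c4ccc(O[C@H](C)[C@H](O)c5ccc(OC)c(OC)c5)c(OC)c4)[C@H](C)[C@H]3C)cc2O)cc1OC | target

Total step count: 15. Longest linear sequence: 10 steps (1, 2, 3, 4, 5, 8, 9, 13, 14, 15, from vanillin).

Steps most likely to fail

Step 2. The risks are insufficient enantio-induction at C4 and C5, partial formation of the trans lactone, and consumption of crotonaldehyde by self-annulation or of the aldehyde by benzoin-type side reactions. The fallback sets out from 2 and returns at 4. Brown asymmetric crotylboration of 2 with the B-(Z)-crotyldiisopinocampheylborane antipode that gives the syn adduct should furnish 4-[(1S,2R)-1-hydroxy-2-methylbut-3-en-1-yl]-2-methoxyphenyl 4-methylbenzenesulfonate F1. Hydroboration of its terminal alkene with 9-borabicyclo[3.3.1]nonane and oxidation with NaBO3 should give 4-[(1S,2R)-1,4-dihydroxy-2-methylbutyl]-2-methoxyphenyl 4-methylbenzenesulfonate F2. Selective oxidation of the primary alcohol with TEMPO and PhI(OAc)2, followed by lactol formation and further oxidation in the same flask, should close the cis-lactone 4.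

Step 8. The risks are poor facial selectivity in the addition to the oxocarbenium ion, loss of sulfinic acid by elimination to the dihydrofuran, and sluggish magnesium insertion into 10.

Step 13. The risks are erosion of configuration at the carbonyl-adjacent carbon by base-induced enolisation of the keto tosylate or of the aryloxy ketone, and incomplete double alkylation. The fallback sets out from 14 and returns at 20. A double Mitsunobu reaction of 14 with ethyl (S)-lactate 15 (PPh3, diisopropyl azodicarboxylate, THF), which inverts the lactate carbon, should give the diethyl bis[(R)-2-aryloxypropanoate] F3, whose ester centres are far less prone to enolisation. Treatment with MeNHOMe·HCl and i-PrMgCl converts it into the bis(N-methoxy-N-methylamide) F4, and addition of 17 to both amide groups gives bis-ketone 20.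

Further compounds
F1 | step 2 | 4-[(1S,2R)-1-hydroxy-2-methylbut-3-en-1-yl]-2-methoxyphenyl 4-methylbenzenesulfonate | O[C@H](c1ccc(OS(=O)(=O)c2ccc(C)cc2)c(OC)c1)[C@H](C)C=C
F2 | step 2 | 4-[(1S,2R)-1,4-dihydroxy-2-methylbutyl]-2-methoxyphenyl 4-methylbenzenesulfonate | O[C@H](c1ccc(OS(=O)(=O)c2ccc(C)cc2)c(OC)c1)[C@H](C)CCO
F3 | step 13 | diethyl ester: 14 with an (R)-1-ethoxy-1-oxopropan-2-yl group on each phenolic oxygen | CCOC(=O)[C@@H](C)Oc1ccc(cc1OCc1ccccc1)[C@H]1O[C@H](c2ccc(O[C@H](C)C(=O)OCC)c(OC)c2)[C@H](C)[C@H]1C
F4 | step 13 | bis(N-methoxy-N-methylamide): 14 with an (R)-1-[methoxy(methyl)amino]-1-oxopropan-2-yl group on each phenolic oxygen | CON(C)C(=O)[C@@H](C)Oc1ccc(cc1OCc1ccccc1)[C@H]1O[C@H](c2ccc(O[C@H](C)C(=O)N(C)OC)c(OC)c2)[C@H](C)[C@H]1C
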